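**Plan**

1. The central ring is numbered C1 and C2 (benzoate carbons), C3 and C6 (4-hydroxyphenyl carbons), C4 and C5 (hydroxyl carbons). The retrosynthesis first removes the two benzoyl C–O bonds and masks the four free hydroxyls as benzyl ethers, then cuts the central ring at C3–C4, C1–C2 and C1–C6.
2. Enabling feature: C1 is an oxygen-bearing ring carbon that can originate from a carbonyl ligand. It lies between the oxygenated alkyne carbon C2 and the aryl-bearing alkene terminus C6, and para to C4, which can be an alkoxycarbene carbon. The central ring is therefore the Dötz adduct of a C4–C5–C6 alkenyl(benzyloxy)carbene chromium complex, a C2–C3 aryl siloxyalkyne and CO.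
3. Forward, carbene part (steps 1–4): 4-(benzyloxy)benzaldehyde and methyl (benzyloxy)acetate give the Z α-benzyloxyacrylic acid; its chloride acylates Na2[Cr(CO)5]; acyloxycarbene alcoholysis installs the O-benzyl carbene. The arylacetylene is oxidized to its ynolate and silylated (step 5).
4. Step 6 closes the central ring, the only ring that is made (both outer rings are bought). It arrives with O1 free, O2 silylated and O4, O5 benzylated.
5. Desilylation, double benzoylation of the O1/O2 catechol and one neutral hydrogenolysis of all four benzyl ethers complete the route (steps 7–9); benzyl is used on every oxygen that must end free so that the benzoates are never exposed to Lewis acid.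
6. Stereochemistry: the target has no stereocentre. The only stereo-element on the way is the Z alkene of the carbene complex, set by thermodynamic condensation and erased on aromatization.

Key step: step 6

Remark: 1-(benzyloxy)-4-ethynylbenzene and methyl 2-(benzyloxy)acetate are taken as catalogue compounds; Cr(CO)6 supplies zerovalent chromium and the C1 carbonyl.

**Route**

Step 1
Reactants: 1 4-(benzyloxy)benzaldehyde; 2 methyl 2-(benzyloxy)acetate
Product: 4 (Z)-2-(benzyloxy)-3-[4-(benzyloxy)phenyl]prop-2-enoic acid, via methyl ester 3 (not isolated)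
Conditions: NaOMe (3 equiv), 2 (2 equiv), MeOH, reflux; then 2 M NaOH, reflux; HCl to pH 2; crystallization
Reagents that add atoms: sodium hydroxide, [Na+].[OH-]
Why: Claisen–Schmidt-type aldol condensation of the alkoxyacetate enolate with the non-enolizable aldehyde, E1cB dehydration and saponification should give the thermodynamically preferred Z acid (aryl trans to the carboxyl group), which crystallization should free of any E isomer.

Step 2
Reactants: 4 (Z)-2-(benzyloxy)-3-[4-(benzyloxy)phenyl]prop-2-enoic acid
Product: 5 (Z)-2-(benzyloxy)-3-[4-(benzyloxy)phenyl]prop-2-enoyl chloride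
Conditions: (COCl)2 (1.3 equiv), DMF (cat.), CH2Cl2, 0 → 25 °C; evaporate, use at once
Reagents that add atoms: oxalyl chloride, O=C(Cl)C(=O)Cl
Why: Vilsmeier-type activation of the carboxylic acid gives the acid chloride under mild conditions that should leave the benzyl ethers and the enol-ether alkene untouched.

Step 3
Reactants: 5 (Z)-2-(benzyloxy)-3-[4-(benzyloxy)phenyl]prop-2-enoyl chloride; 6 chromium hexacarbonyl
Product: 9 tetramethylammonium pentacarbonyl[(Z)-2-(benzyloxy)-3-[4-(benzyloxy)phenyl]-1-oxidoprop-2-en-1-ylidene]chromate, via disodium pentacarbonylchromate 7 (not isolated), via sodium acylchromate 8 (not isolated)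
Conditions: Cr(CO)6, NaC10H8 (sodium naphthalenide, 2 equiv), THF, −78 °C; 5, −78 → 0 °C; then Me4NBr, degassed H2O, 0 °C
Reagents that add atoms: tetramethylammonium bromide, C[N+](C)(C)C.[Br-]
Why: Acyl substitution of the acid chloride by the strongly nucleophilic pentacarbonylchromate dianion (the acid-chloride entry to Fischer acylmetalates, which avoids a vinyllithium that the benzyl ethers would not tolerate) forms the Cr–C4 bond, and cation metathesis should give the storable ammonium acylate.

Step 4
Reactants: 9 tetramethylammonium pentacarbonyl[(Z)-2-(benzyloxy)-3-[4-(benzyloxy)phenyl]-1-oxidoprop-2-en-1-ylidene]chromate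
Product: 11 pentacarbonyl[(Z)-1,2-bis(benzyloxy)-3-[4-(benzyloxy)phenyl]prop-2-en-1-ylidene]chromium, via acetoxycarbene complex 10 (not isolated)
Conditions: AcBr (1.05 equiv), CH2Cl2, −40 °C; BnOH (1.5 equiv), −40 → 25 °C
Reagents that add atoms: benzyl alcohol, OCc1ccccc1
Why: O-Acylation of the acylate gives an acyloxycarbene whose acetate is displaced by benzyl alcohol at the electrophilic carbene carbon (acyloxycarbene alcoholysis, the standard route to Fischer carbenes with alkoxy groups other than methoxy, established for alkenyl acylates).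

Step 5
Reactants: 12 1-(benzyloxy)-4-ethynylbenzene
Product: 15 [[4-(benzyloxy)phenyl]ethynyloxy]triisopropylsilane, via lithium acetylide 13 (not isolated), via lithium ynolate 14 (not isolated)
Conditions: LiN(SiMe3)2 (2.2 equiv), THF, −78 °C; t-BuOOH (1.0 equiv, anhydrous), −78 → 0 °C; TIPSOTf (1.1 equiv), −78 → 0 °C
Reagents that add atoms: tert-butyl hydroperoxide, CC(C)(C)OO; triisopropylsilyl trifluoromethanesulfonate, CC(C)[Si](OS(=O)(=O)C(F)(F)F)(C(C)C)C(C)C
Why: Oxidation of the lithium acetylide by lithium tert-butyl peroxide gives the lithium ynolate, which the hard, bulky silyl triflate should trap on oxygen to give the isolable triisopropylsilyl ynol ether (peroxide oxidation of acetylides to ynolates followed by O-silylation).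

Step 6
Reactants: 11 pentacarbonyl[(Z)-1,2-bis(benzyloxy)-3-[4-(benzyloxy)phenyl]prop-2-en-1-ylidene]chromium; 15 [[4-(benzyloxy)phenyl]ethynyloxy]triisopropylsilane
Product: 17 4,4'',5',6'-tetrakis(benzyloxy)-3'-[(triisopropylsilyl)oxy]-1,1':4',1''-terphenyl-2'-ol, via tricarbonylchromium arene complex 16 (not isolated)
Conditions: 15 (1.5 equiv), THF (0.2 M), 50 °C, argon, dark; then blue LED (450 nm), 25 °C; then air, 25 °C
Reagents that add atoms: none
Why: Proposed new method: thermal loss of one carbonyl ligand from 11 opens a site for the siloxyalkyne, whose aryl-substituted carbon (the nucleophilic end of the ynol ether) attacks the electrophilic carbene carbon to make C3–C4, so that the siloxy carbon becomes the new carbene carbon and takes up a carbonyl ligand by migratory insertion to give a chromium-bound dienylketene (C1–C2). The central ring then closes by 6π-electrocyclization of that dienylketene onto the aryl-bearing alkene terminus (C1–C6), and tautomerization of the cyclohexadienone gives the phenol, held as the Cr(CO)3 complex 16 until air and light release 17. The closest known reaction type is the Dötz benzannulation of alkenyl(alkoxy)carbene chromium complexes, α-alkoxyalkenyl ones included, with carbon-substituted alkynes; a 1-siloxyalkyne has not been shown as the alkyne partner. No stereocentre is formed and the Z geometry of 11 disappears on aromatization. The step needs the siloxy carbon next to the carbonyl-derived C1, which is favoured both by the ynol-ether polarization (the sense in which ynamines insert into Fischer carbenes) and by the usual placing of the bulkier alkyne terminus beside the new phenol carbon. If the oxygen-stabilized dienyl(siloxy)carbene resists thermal carbonyl insertion, the visible-light stage should drive it as in the photochemical benzannulation of dienyl(alkoxy)carbene chromium complexes, while an alkenyl (not aryl) carbene in the donor solvent THF disfavours five-membered closure.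

Step 7
Reactants: 17 4,4'',5',6'-tetrakis(benzyloxy)-3'-[(triisopropylsilyl)oxy]-1,1':4',1''-terphenyl-2'-ol
Product: 18 4,4'',5',6'-tetrakis(benzyloxy)-1,1':4',1''-terphenyl-2',3'-diol
Conditions: Bu4NF (1.1 equiv), AcOH (1.1 equiv), THF, 0 °C, argon
Reagents that add atoms: none
Why: Fluoride-induced cleavage of the aryl silyl ether, buffered with acetic acid and kept under argon so that the electron-rich catechol is not oxidized as its phenoxide; silyl migration between O1 and O2 is irrelevant because both oxygens are freed.

Step 8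
Reactants: 18 4,4'',5',6'-tetrakis(benzyloxy)-1,1':4',1''-terphenyl-2',3'-diol
Product: 19 4,4'',5',6'-tetrakis(benzyloxy)-1,1':4',1''-terphenyl-2',3'-diyl dibenzoate
Conditions: BzCl (3 equiv), Et3N (4 equiv), DMAP (0.2 equiv), CH2Cl2, 0 → 25 °C
Reagents that add atoms: benzoyl chloride, O=C(Cl)c1ccccc1
Why: DMAP-catalysed O-acylation with excess benzoyl chloride should esterify both hindered catechol hydroxyls, which are the only free OH groups in 18.

Step 9
Reactants: 19 4,4'',5',6'-tetrakis(benzyloxy)-1,1':4',1''-terphenyl-2',3'-diyl dibenzoate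
Product: 20 4,4'',5',6'-tetrahydroxy-1,1':4',1''-terphenyl-2',3'-diyl dibenzoate (CNP0216579.0)
Conditions: H2 (1 atm), Pd/C (10% palladium on carbon), EtOAc–THF, 25 °C; filtration under argon
Reagents that add atoms: none
Why: Heterogeneous palladium-catalysed hydrogenolysis cleaves the four benzylic C–O bonds under neutral conditions that aryl benzoates tolerate, and because the freed O4 and O5 are never ortho to a benzoate no acyl migration can follow.

**Compound list**

1 | 4-(benzyloxy)benzaldehyde | O=Cc1ccc(OCc2ccccc2)cc1 | starting material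
2 | methyl 2-(benzyloxy)acetate | COC(=O)COCc1ccccc1 | starting material
3 | methyl (Z)-2-(benzyloxy)-3-[4-(benzyloxy)phenyl]prop-2-enoate | COC(=O)/C(OCc1ccccc1)=C/c1ccc(OCc2ccccc2)cc1 | intermediate
4 | (Z)-2-(benzyloxy)-3-[4-(benzyloxy)phenyl]prop-2-enoic acid | OC(=O)/C(OCc1ccccc1)=C/c1ccc(OCc2ccccc2)cc1 | intermediate
5 | (Z)-2-(benzyloxy)-3-[4-(benzyloxy)phenyl]prop-2-enoyl chloride | O=C(Cl)/C(OCc1ccccc1)=C/c1ccc(OCc2ccccc2)cc1 | intermediate
6 | chromium hexacarbonyl, Cr(CO)6 | O=C=[Cr](=C=O)(=C=O)(=C=O)(=C=O)=C=O | starting material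
7 | disodium pentacarbonylchromate, Na2[Cr(CO)5] | [Na+].[Na+].O=C=[Cr-2](=C=O)(=C=O)(=C=O)=C=O | intermediate
8 | sodium pentacarbonyl[(Z)-2-(benzyloxy)-3-[4-(benzyloxy)phenyl]-1-oxidoprop-2-en-1-ylidene]chromate | [Na+].[O-]C(=[Cr](=C=O)(=C=O)(=C=O)(=C=O)=C=O)/C(OCc1ccccc1)=C/c1ccc(OCc2ccccc2)cc1 | intermediate
9 | tetramethylammonium pentacarbonyl[(Z)-2-(benzyloxy)-3-[4-(benzyloxy)phenyl]-1-oxidoprop-2-en-1-ylidene]chromate | C[N+](C)(C)C.[O-]C(=[Cr](=C=O)(=C=O)(=C=O)(=C=O)=C=O)/C(OCc1ccccc1)=C/c1ccc(OCc2ccccc2)cc1 | intermediate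
10 | pentacarbonyl[(Z)-1-(acetyloxy)-2-(benzyloxy)-3-[4-(benzyloxy)phenyl]prop-2-en-1-ylidene]chromium | CC(=O)OC(=[Cr](=C=O)(=C=O)(=C=O)(=C=O)=C=O)/C(OCc1ccccc1)=C/c1ccc(OCc2ccccc2)cc1 | intermediate
11 | pentacarbonyl[(Z)-1,2-bis(benzyloxy)-3-[4-(benzyloxy)phenyl]prop-2-en-1-ylidene]chromium | O=C=[Cr](=C=O)(=C=O)(=C=O)(=C=O)=C(OCc1ccccc1)/C(OCc1ccccc1)=C/c1ccc(OCc2ccccc2)cc1 | intermediate
12 | 1-(benzyloxy)-4-ethynylbenzene | C#Cc1ccc(OCc2ccccc2)cc1 | starting material
13 | lithium [4-(benzyloxy)phenyl]acetylide | [Li]C#Cc1ccc(OCc2ccccc2)cc1 | intermediate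
14 | lithium 2-[4-(benzyloxy)phenyl]ethynolate | [Li+].[O-]C#Cc1ccc(OCc2ccccc2)cc1 | intermediate
15 | [[4-(benzyloxy)phenyl]ethynyloxy]triisopropylsilane | CC(C)[Si](OC#Cc1ccc(OCc2ccccc2)cc1)(C(C)C)C(C)C | intermediate
16 | tricarbonyl(η6-arene)chromium complex of 17, chromium on the central ring (π-bonding written as two dot-joined parts) | c1ccccc1COc1c(OCc2ccccc2)c(-c2ccc(OCc3ccccc3)cc2)c(O[Si](C(C)C)(C(C)C)C(C)C)c(O)c1-c1ccc(OCc2ccccc2)cc1.O=C=[Cr](=C=O)=C=O | intermediate
17 | 4,4'',5',6'-tetrakis(benzyloxy)-3'-[(triisopropylsilyl)oxy]-1,1':4',1''-terphenyl-2'-ol | c1ccccc1COc1c(OCc2ccccc2)c(-c2ccc(OCc3ccccc3)cc2)c(O[Si](C(C)C)(C(C)C)C(C)C)c(O)c1-c1ccc(OCc2ccccc2)cc1 | intermediate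
18 | 4,4'',5',6'-tetrakis(benzyloxy)-1,1':4',1''-terphenyl-2',3'-diol | c1ccccc1COc1c(OCc2ccccc2)c(-c2ccc(OCc3ccccc3)cc2)c(O)c(O)c1-c1ccc(OCc2ccccc2)cc1 | intermediate
19 | 4,4'',5',6'-tetrakis(benzyloxy)-1,1':4',1''-terphenyl-2',3'-diyl dibenzoate | c1ccccc1COc1c(OCc2ccccc2)c(-c2ccc(OCc3ccccc3)cc2)c(OC(=O)c2ccccc2)c(OC(=O)c2ccccc2)c1-c1ccc(OCc2ccccc2)cc1 | intermediate
20 | 4,4'',5',6'-tetrahydroxy-1,1':4',1''-terphenyl-2',3'-diyl dibenzoate (CNP0216579.0) | O=C(Oc1c(OC(=O)c2ccccc2)c(-c2ccc(O)cc2)c(O)c(O)c1-c1ccc(O)cc1)c1ccccc1 | target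

**Step count and risks**

Total: 9 steps. Longest linear sequence: 8 steps (1, 2, 3, 4, 6, 7, 8, 9 from aldehyde 1); the alkyne branch adds step 5.

Steps most likely to fail:

Step 6. The cascade may stop after alkyne insertion because the siloxy-stabilized carbene does not take up a carbonyl ligand. The ynol ether may also be consumed through protonation by the phenol being formed, or the ring may close to a five-membered product without carbonyl insertion. The fallback uses known chemistry, sets out from 12 (with 11) and comes back at 18. Deprotonation of 12 (n-BuLi, THF, −78 °C), borylation with 2-isopropoxy-4,4,5,5-tetramethyl-1,3,2-dioxaborolane and quench with HCl·Et2O should give 2-{[4-(benzyloxy)phenyl]ethynyl}-4,4,5,5-tetramethyl-1,3,2-dioxaborolane F1. Its Dötz benzannulation with 11 (THF, 50 °C, then air) is a known alkynylboronate variant in which the boryl carbon is expected beside the carbonyl-derived carbon, and should give 4,4'',5',6'-tetrakis(benzyloxy)-3'-(4,4,5,5-tetramethyl-1,3,2-dioxaborolan-2-yl)-1,1':4',1''-terphenyl-2'-ol F2. Oxidation of the C–B bond (NaBO3·4H2O, THF–H2O, 25 °C) then gives catechol 18 directly, so step 7 is skipped.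

Step 3. The strongly reducing dianion may transfer an electron to the enoyl chloride, or add to it in conjugate fashion, instead of substituting at the acyl carbon; the alkene geometry may also scramble. The fallback sets out from 6 (with 1) and comes back at 11, forming the C5=C6 alkene only after the metal is in place. Benzyloxymethyllithium (from Bu3SnCH2OBn and n-BuLi, THF, −78 °C) adds to Cr(CO)6 in the classical Fischer manner, and Me4NBr gives tetramethylammonium pentacarbonyl[2-(benzyloxy)-1-oxidoethylidene]chromate F3. Acetyl bromide (CH2Cl2, −40 °C) converts it to pentacarbonyl[1-(acetyloxy)-2-(benzyloxy)ethylidene]chromium F4, which benzyl alcohol turns into pentacarbonyl[1,2-bis(benzyloxy)ethylidene]chromium F5. Aldol condensation of its acidic α-CH2 group with aldehyde 1 (Et3N, Me3SiCl, Et2O, 25 °C) should then give 11 with the aryl group trans to the bulky carbene carbon; steps 1, 2 and 4 are bypassed.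

Step 4. The acyloxycarbene may decompose thermally before acetate is displaced, or benzyl alcohol may add to the activated alkene. The fallback sets out from 9 and comes back at 11 without any new compound (F0). Acylate 9 is O-alkylated directly with benzyl trifluoromethanesulfonate, made at −78 °C from benzyl alcohol, Tf2O and 2,6-di-tert-butyl-4-methylpyridine in CH2Cl2. This is alkylation of an acylmetalate by an alkyl triflate: the acylate oxygen is kept and benzylated, so no acyloxycarbene is involved.

**Further compounds**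

F1 | step 6 | 2-{[4-(benzyloxy)phenyl]ethynyl}-4,4,5,5-tetramethyl-1,3,2-dioxaborolane | CC1(C)OB(C#Cc2ccc(OCc3ccccc3)cc2)OC1(C)C
F2 | step 6 | 4,4'',5',6'-tetrakis(benzyloxy)-3'-(4,4,5,5-tetramethyl-1,3,2-dioxaborolan-2-yl)-1,1':4',1''-terphenyl-2'-ol | c1ccccc1COc1c(OCc2ccccc2)c(-c2ccc(OCc3ccccc3)cc2)c(B2OC(C)(C)C(C)(C)O2)c(O)c1-c1ccc(OCc2ccccc2)cc1
F3 | step 3 | tetramethylammonium pentacarbonyl[2-(benzyloxy)-1-oxidoethylidene]chromate | C[N+](C)(C)C.[O-]C(COCc1ccccc1)=[Cr](=C=O)(=C=O)(=C=O)(=C=O)=C=O
F4 | step 3 | pentacarbonyl[1-(acetyloxy)-2-(benzyloxy)ethylidene]chromium | CC(=O)OC(COCc1ccccc1)=[Cr](=C=O)(=C=O)(=C=O)(=C=O)=C=O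
F5 | step 3 | pentacarbonyl[1,2-bis(benzyloxy)ethylidene]chromium | O=C=[Cr](=C=O)(=C=O)(=C=O)(=C=O)=C(OCc1ccccc1)COCc1ccccc1
F0 | step 4 | none | none
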